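Assumption: germacrane numbering (C1–C15) is used for all fragments, and for each chiral catalyst the antipode that gives the drawn configuration is meant.

**Retrosynthetic overview**
1. 22 comes from 21. The C14 silyl ether is the only protecting group carried.
2. 21 comes from lactol 6 (C1–C6, C15) and allylboronate 18 (C7–C14 plus angelate). They are joined and cyclised in one flask: C6–C7 by allylboration, O–C12 by lactonisation, C1=C10 by ring-closing metathesis.
3. Ring order: the six-membered lactol is spent, the γ-lactone forms first, and the ten-membered carbocycle forms second.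
4. 18 comes from ynoate 16, where syn addition of H and CH2B fixes the alkene geometry that encodes the trans-lactone. 16 comes from ynal 12, allylboronate 9 (sets C8) and angelic acid 14.
5. 6 comes from acrolein 3 and senecioate dienolate 2. The dihydropyranone ring stores C2 and the Z C4=C5 bond.

Step 1
Reactants: 1 methyl 3-methylbut-2-enoate
Product: 2 1-methoxy-3-methyl-1-(trimethylsilyloxy)buta-1,3-diene
Conditions: LiN(i-Pr)2, THF, −78 °C; Me3SiCl
Reagents that add atoms: chlorotrimethylsilane C[Si](C)(C)Cl
Why: Kinetic γ-deprotonation of the senecioate and O-silylation (silyl ketene acetal formation) give the vinylogous Mukaiyama donor, and no stereocentre is formed.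

Step 2
Reactants: 2 1-methoxy-3-methyl-1-(trimethylsilyloxy)buta-1,3-diene; 3 acrolein
Product: 5 (6S)-4-methyl-6-vinyl-5,6-dihydro-2H-pyran-2-one, via open-chain Z-aldol 4 (not isolated)
Conditions: Cu(OTf)2 (10 mol %), (S)-Tol-BINAP (11 mol %), Bu4N(Ph3SiF2) (20 mol %), THF, −78 °C to rt
Reagents that add atoms: none
Why: In this catalytic asymmetric vinylogous Mukaiyama aldol–lactonisation the chiral copper dienolate adds through its γ-carbon to one face of the aldehyde (sets C2 as S), and the aldolate closes onto the ester so that the ring fixes the Z C4=C5 geometry.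

Step 3
Reactants: 5 (6S)-4-methyl-6-vinyl-5,6-dihydro-2H-pyran-2-one
Product: 6 (6S)-4-methyl-6-vinyl-5,6-dihydro-2H-pyran-2-ol (anomer mixture)
Conditions: i-Bu2AlH (1.05 equiv), CH2Cl2, −78 °C
Reagents that add atoms: none
Why: In this partial lactone reduction the tetrahedral aluminium acetal survives at −78 °C, so the product stops at the lactol, which holds the Z-enal (C6) and the C2 hydroxyl in masked form without touching C2.

Step 4
Reactants: 7 2-methylenepropane-1,3-diol
Product: 8 2-{[(tert-butyldimethylsilyl)oxy]methyl}prop-2-en-1-ol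
Conditions: NaH (1.0 equiv), THF, 0 °C; t-BuMe2SiCl (1.0 equiv)
Reagents that add atoms: tert-butyldimethylsilyl chloride CC(C)(C)[Si](C)(C)Cl
Why: Monosilylation of a symmetrical diol through its sparingly soluble monosodium alkoxide is selective for one hydroxyl, and no stereocentre is involved.

Step 5
Reactants: 8 2-{[(tert-butyldimethylsilyl)oxy]methyl}prop-2-en-1-ol
Product: 9 pinacol 2-{[(tert-butyldimethylsilyl)oxy]methyl}allylboronate
Conditions: B2pin2, Pd(MeCN)4(BF4)2 (5 mol %), DMSO/MeOH, rt
Reagents that add atoms: bis(pinacolato)diboron CC1(C)OB(OC1(C)C)B1OC(C)(C)C(C)(C)O1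
Why: Palladium-catalysed allylic C–OH borylation runs through an η3-allyl complex whose two termini are equivalent CH2 groups, so only one regioisomer can form.

Step 6
Reactants: 10 3,3-diethoxyprop-1-yne
Product: 11 methyl 4,4-diethoxybut-2-ynoate
Conditions: n-BuLi, THF, −78 °C; ClCO2Me
Reagents that add atoms: methyl chloroformate COC(=O)Cl
Why: C-acylation of the lithium acetylide with a chloroformate is clean because the acetal masks the aldehyde.

Step 7
Reactants: 11 methyl 4,4-diethoxybut-2-ynoate
Product: 12 methyl 4-oxobut-2-ynoate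
Conditions: p-TsOH (cat.), acetone/H2O, rt; used at once
Reagents that add atoms: water O
Why: Acid-catalysed acetal hydrolysis frees the ynal, which has no enolisable position and is taken on without storage.

Step 8
Reactants: 9 pinacol 2-{[(tert-butyldimethylsilyl)oxy]methyl}allylboronate; 12 methyl 4-oxobut-2-ynoate
Product: 13 methyl (4S)-4-hydroxy-6-{[(tert-butyldimethylsilyl)oxy]methyl}hept-6-en-2-ynoate
Conditions: (S)-TRIP phosphoric acid (5 mol %), toluene, −30 °C
Reagents that add atoms: none
Why: In this chiral Brønsted acid catalysed allylboration the phosphoric acid hydrogen-bonds to a boronate oxygen in the closed six-membered transition state and shields one aldehyde face, which sets C8 as S.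

Step 9
Reactants: 13 methyl (4S)-4-hydroxy-6-{[(tert-butyldimethylsilyl)oxy]methyl}hept-6-en-2-ynoate; 14 angelic acid
Product: 16 methyl (4S)-4-(angeloyloxy)-6-{[(tert-butyldimethylsilyl)oxy]methyl}hept-6-en-2-ynoate, via mixed anhydride 15 (not isolated)
Conditions: 2,4,6-Cl3C6H2COCl, Et3N, toluene, rt; then 13, 75 °C
Reagents that add atoms: none
Why: Yamaguchi esterification run by heating the preformed mixed anhydride without a nucleophilic amine acylates O8 with retention at C8 and avoids Z-to-E drift of the angelate to the tiglate.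

Step 10
Reactants: 16 methyl (4S)-4-(angeloyloxy)-6-{[(tert-butyldimethylsilyl)oxy]methyl}hept-6-en-2-ynoate
Product: 18 methyl (2Z,4S)-4-(angeloyloxy)-2-[(pinacolboryl)methyl]-6-{[(tert-butyldimethylsilyl)oxy]methyl}hepta-2,6-dienoate, via alpha-alumino enoate 17 (not isolated)
Conditions: i-Bu2AlH, HMPA, THF, 0 °C; then ICH2Bpin, 0 °C to rt
Reagents that add atoms: 2-(iodomethyl)-4,4,5,5-tetramethyl-1,3,2-dioxaborolane ICB1OC(C)(C)C(C)(C)O1
Why: Syn-hydroalumination of the ynoate puts H on C7 and Al on the α-carbon, and trapping with the halomethylboronate (boron ate complex, then 1,2-metallate shift with loss of iodide) keeps the geometry, so C8 ends cis to the ester and is itself untouched.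

Step 11
Reactants: 6 (6S)-4-methyl-6-vinyl-5,6-dihydro-2H-pyran-2-ol; 18 methyl (2Z,4S)-4-(angeloyloxy)-2-[(pinacolboryl)methyl]-6-{[(tert-butyldimethylsilyl)oxy]methyl}hepta-2,6-dienoate
Product: 21 14-O-(tert-butyldimethylsilyl) ether of 22, via seco hydroxy ester 19 (not isolated), via lactone diene 20 (not isolated)
Conditions: 6 (1.3 equiv), toluene (0.5 M), 90 °C, 36 h; then diluted to 1 mM with degassed toluene, second-generation Hoveyda–Grubbs catalyst (2 × 5 mol %), 1,4-benzoquinone (10 mol %), 90 °C, Ar sparge
Reagents that add atoms: none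
Why: Proposed new method: the lactol releases its (Z)-δ-hydroxy-enal, whose hydroxyl can exchange onto boron and raise the effective molarity, and the aldehyde then reacts with the 2-alkoxycarbonyl allylboronate through a closed Zimmerman–Traxler chair (allylboration) in which the C8 substituent trans to CH2B sits equatorial and gives the 6,7-anti pair (6R,7R, hence the trans-lactone), while A(1,3) strain between H-8 and the cis ester locks the rotamer so that the aldehyde arrives anti to the angelate C–O bond; the boron alkoxide at O6 then expels MeOBpin to close the γ-lactone (O8 is blocked and O2 would need a nine-membered ring), and after dilution the ruthenium carbene loads on the C1 vinyl group and closes onto the 1,1-disubstituted C10 alkene, the ten-membered ring accepting only the ring-cis C1=C10 geometry; the closest known reaction types are thermal allylboration–lactonisation of 2-alkoxycarbonyl allylboronates and allylation/ring-closing-metathesis routes to medium-ring α-methylene lactones, merged here without isolation and neutral enough for the C8 angelate, which an allyl-metal reagent would eliminate.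

Step 12
Reactants: 21 14-O-(tert-butyldimethylsilyl) ether of 22
Product: 22 CNP0270898.1
Conditions: HF·pyridine, THF/pyridine, 0 °C
Reagents that add atoms: none
Why: Buffered fluoride desilylation cleaves the primary allylic silyl ether and leaves the angelate, the α-methylene lactone and all four stereocentres untouched.

**Compound list**
1 | methyl 3-methylbut-2-enoate | COC(=O)C=C(C)C | starting material
2 | 1-methoxy-3-methyl-1-(trimethylsilyloxy)buta-1,3-diene | COC(=CC(C)=C)O[Si](C)(C)C | intermediate
3 | acrolein | C=CC=O | starting material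
4 | methyl (2Z,5S)-5-hydroxy-3-methylhepta-2,6-dienoate, present as its copper aldolate | COC(=O)/C=C(/C)C[C@H](O)C=C | intermediate
5 | (6S)-4-methyl-6-vinyl-5,6-dihydro-2H-pyran-2-one | O=C1C=C(C)C[C@@H](C=C)O1 | intermediate
6 | (6S)-4-methyl-6-vinyl-5,6-dihydro-2H-pyran-2-ol, anomer mixture | OC1C=C(C)C[C@@H](C=C)O1 | intermediate
7 | 2-methylenepropane-1,3-diol | C=C(CO)CO | starting material
8 | 2-{[(tert-butyldimethylsilyl)oxy]methyl}prop-2-en-1-ol | C=C(CO)CO[Si](C)(C)C(C)(C)C | intermediate
9 | pinacol 2-{[(tert-butyldimethylsilyl)oxy]methyl}allylboronate | C=C(CO[Si](C)(C)C(C)(C)C)CB1OC(C)(C)C(C)(C)O1 | intermediate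
10 | 3,3-diethoxyprop-1-yne | C#CC(OCC)OCC | starting material
11 | methyl 4,4-diethoxybut-2-ynoate | CCOC(OCC)C#CC(=O)OC | intermediate
12 | methyl 4-oxobut-2-ynoate | O=CC#CC(=O)OC | intermediate
13 | methyl (4S)-4-hydroxy-6-{[(tert-butyldimethylsilyl)oxy]methyl}hept-6-en-2-ynoate | C=C(CO[Si](C)(C)C(C)(C)C)C[C@H](O)C#CC(=O)OC | intermediate
14 | angelic acid, (Z)-2-methylbut-2-enoic acid | C/C=C(/C)C(=O)O | starting material
15 | angelic 2,4,6-trichlorobenzoic anhydride | C/C=C(/C)C(=O)OC(=O)c1c(Cl)cc(Cl)cc1Cl | intermediate
16 | methyl (4S)-4-(angeloyloxy)-6-{[(tert-butyldimethylsilyl)oxy]methyl}hept-6-en-2-ynoate | C=C(CO[Si](C)(C)C(C)(C)C)C[C@H](OC(=O)/C(C)=C\C)C#CC(=O)OC | intermediate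
17 | α-(diisobutylalumino) enoate from 16, with Al trans and ester cis to C8 | C=C(CO[Si](C)(C)C(C)(C)C)C[C@H](OC(=O)/C(C)=C\C)/C=C(/[Al](CC(C)C)CC(C)C)C(=O)OC | intermediate
18 | methyl (2Z,4S)-4-(angeloyloxy)-2-[(pinacolboryl)methyl]-6-{[(tert-butyldimethylsilyl)oxy]methyl}hepta-2,6-dienoate | C=C(CO[Si](C)(C)C(C)(C)C)C[C@H](OC(=O)/C(C)=C\C)/C=C(/CB1OC(C)(C)C(C)(C)O1)C(=O)OC | intermediate
19 | seco hydroxy ester with the C6–C7 bond made (2S,6R,7S,8S; same spatial arrangement as 22), present as its O6 boron alkoxide | COC(=O)C(=C)[C@@H]([C@H](O)/C=C(/C)C[C@H](O)C=C)[C@@H](OC(=O)/C(C)=C\C)CC(=C)CO[Si](C)(C)C(C)(C)C | intermediate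
20 | trans-α-methylene-γ-lactone diene (2S,6R,7R,8S) with C1 vinyl and C10 methylene still open | C=C1C(=O)O[C@H](/C=C(/C)C[C@H](O)C=C)[C@H]1[C@@H](OC(=O)/C(C)=C\C)CC(=C)CO[Si](C)(C)C(C)(C)C | intermediate
21 | 14-O-(tert-butyldimethylsilyl) ether of 22 (2S,6R,7R,8S) | C=C1C(=O)O[C@@H]2/C=C(/C)C[C@H](O)/C=C(/CO[Si](C)(C)C(C)(C)C)C[C@H](OC(=O)/C(C)=C\C)[C@@H]12 | intermediate
22 | CNP0270898.1, 8α-angeloyloxy-2,14-dihydroxy-cis,cis-germacra-1(10),4,11(13)-trien-12,6α-olide (2S,6R,7R,8S) | C=C1C(=O)O[C@@H]2/C=C(/C)C[C@H](O)/C=C(/CO)C[C@H](OC(=O)/C(C)=C\C)[C@@H]12 | target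

**Step count**
- Total step count: 12.
- Longest linear sequence: 7 steps (10 → 11 → 12 → 13 → 16 → 18 → 21 → 22). The branch 7 → 8 → 9 → 13 → 22 is equally long.

**Steps most likely to fail**

**Step 11.** The risks are slow addition to a masked β,β-disubstituted enal, the wrong face at C7, and a strained ring closure. The fallback sets out from 6 and 18 and comes back at 22, with the order of ring formation reversed.
- The union is run alone with Sc(OTf)3 (10 mol %) in CH2Cl2 at 0 °C and stopped at hydroxy ester 19.
- 19 is capped with Et3SiOTf/2,6-lutidine as the bis(triethylsilyl) ether F1.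
- The flexible open chain is closed first by ring-closing metathesis to the monocyclic cyclodecadiene ester F2, where diastereomers can be separated.
- HF·pyridine followed by a trace of camphorsulfonic acid then removes all three silyl groups and closes the lactone last, giving 22 directly.

**Step 10.** The risks are loss of vinylalane geometry and attack on the propargylic angelate. The fallback sets out from 16 and comes back at 18, replacing the metallate shift by cross-coupling.
- Pd(PPh3)4-catalysed syn-hydrostannation with Bu3SnH gives the α-stannyl enoate F3.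
- Iodine exchanges tin for iodine with retention, giving the α-iodo enoate F4.
- Pd(PPh3)4-catalysed Negishi coupling with IZnCH2Bpin installs the CH2B group and returns to 18.

**Step 2.** The risks are acrolein polymerisation, Michael addition and moderate ee. The fallback sets out from 3 and comes back at 5, building the ring by metathesis instead of aldol–lactonisation.
- Acrolein is methallylated with B-methallyldiisopinocampheylborane to (S)-5-methylhexa-1,5-dien-3-ol F5.
- Acryloyl chloride/Et3N gives the acrylate F6.
- Second-generation Grubbs catalyst closes the acrylate onto the methallyl group to give 5.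

Further compounds
F1 | step 11 | bis(triethylsilyl) ether of 19 | COC(=O)C(=C)[C@@H]([C@H](O[Si](CC)(CC)CC)/C=C(/C)C[C@H](O[Si](CC)(CC)CC)C=C)[C@@H](OC(=O)/C(C)=C\C)CC(=C)CO[Si](C)(C)C(C)(C)C
F2 | step 11 | monocyclic cis,cis-cyclodecadiene methyl ester, tris-silyl protected | COC(=O)C(=C)[C@H]1[C@H](O[Si](CC)(CC)CC)/C=C(/C)C[C@H](O[Si](CC)(CC)CC)/C=C(/CO[Si](C)(C)C(C)(C)C)C[C@@H]1OC(=O)/C(C)=C\C
F3 | step 10 | α-(tributylstannyl) enoate from 16 | C=C(CO[Si](C)(C)C(C)(C)C)C[C@H](OC(=O)/C(C)=C\C)/C=C(/[Sn](CCCC)(CCCC)CCCC)C(=O)OC
F4 | step 10 | α-iodo enoate from F3 | C=C(CO[Si](C)(C)C(C)(C)C)C[C@H](OC(=O)/C(C)=C\C)/C=C(/I)C(=O)OC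
F5 | step 2 | (S)-5-methylhexa-1,5-dien-3-ol | C=C(C)C[C@H](O)C=C
F6 | step 2 | (S)-5-methylhexa-1,5-dien-3-yl acrylate | C=C(C)C[C@H](OC(=O)C=C)C=C
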